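**Plan**
Retrosynthesis: remove three MOM groups. Then cut the bond between pyrone C2 of the apigenin half (half II) and C1 of its B ring, which is the phenoxy ring, para to the ether oxygen. Then cut the O–aryl bond of the C8–O–aryl ether of the methylated half (half I), and last the C8–O bond.
Enabling feature: in a bare chromone, the C2–H of the γ-pyrone ring sits on an sp2 carbon bound to ring O1 and vinylogous to C4=O. It is the most acidic C–H, so this natural acceptor carbon can be zincated (polarity reversal) and joined to the acceptor carbon of an aryl bromide.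
Forward, half I: commercial 7,4'-di-O-methylapigenin is hydroxylated at C8, the hindered 8-OH is arylated with a 4-bromophenyl group, and the 5-OH is masked.
Forward, half II: commercial 5,7-dihydroxychromone is masked, zincated at C2 and coupled, which completes the second flavone nucleus. One acid treatment then frees three phenols.
No ring is built, because all six rings are purchased. The OMe/OH pattern follows from the choice of halves, not from selective methylation.
Stereochemistry: none to set. The target has no stereocentre, and its ether and aryl–pyrone axes rotate freely.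

Key step: step 5

Remark: the target is achiral, so the request for a single enantiomer has no bearing on the route and no SMILES carries a stereodescriptor.

**Step 1**
Reactants: 1 5-hydroxy-7-methoxy-2-(4-methoxyphenyl)chromen-4-one (7,4'-di-O-methylapigenin)
Product: 3 5,8-dihydroxy-7-methoxy-2-(4-methoxyphenyl)chromen-4-one, via potassium flavon-8-yl sulfate 2 (not isolated)
Conditions: K2S2O8, aq KOH, pyridine, 15–20 °C; then conc. HCl, 90 °C, N2
Reagents that add atoms: potassium persulfate [K+].[K+].[O-]S(=O)(=O)OOS(=O)(=O)[O-]
Why: Elbs persulfate oxidation, in which the 5-phenolate attacks the peroxide oxygen through its para carbon C8 to give aryl sulfate 2, which acid hydrolysis should convert into the quinol, a classical transformation of 5-hydroxyflavones.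

**Step 2**
Reactants: 3 5,8-dihydroxy-7-methoxy-2-(4-methoxyphenyl)chromen-4-one; 4 bis(4-bromophenyl)iodonium triflate
Product: 5 8-(4-bromophenoxy)-5-hydroxy-7-methoxy-2-(4-methoxyphenyl)chromen-4-one
Conditions: t-BuOK (1.0 equiv), degassed DMF, 0 °C; then 4 (1.1 equiv), 40 °C, Ar
Reagents that add atoms: none
Why: Metal-free O-arylation of a phenolate with a diaryliodonium salt (ligand exchange at I(III), then ligand coupling) tolerates two ortho substituents, and the 8-OH should react in preference to the 5-OH, which is held in the hydrogen bond to C4=O and stays protonated with one equivalent of base.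

**Step 3**
Reactants: 5 8-(4-bromophenoxy)-5-hydroxy-7-methoxy-2-(4-methoxyphenyl)chromen-4-one
Product: 6 8-(4-bromophenoxy)-7-methoxy-5-(methoxymethoxy)-2-(4-methoxyphenyl)chromen-4-one
Conditions: NaH, MOMCl, DMF, 0 °C → rt
Reagents that add atoms: chloromethyl methyl ether (MOMCl) COCCl
Why: MOM protection by Williamson-type O-alkylation, in which irreversible deprotonation with NaH breaks the chelate and removes the only acidic proton of half I before it meets the organozinc.

**Step 4**
Reactants: 7 5,7-dihydroxychromen-4-one
Product: 8 5,7-bis(methoxymethoxy)chromen-4-one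
Conditions: NaH (3 equiv), MOMCl (3 equiv), DMF, 0 °C → rt
Reagents that add atoms: chloromethyl methyl ether (MOMCl) COCCl
Why: Double MOM protection by Williamson-type O-alkylation, where the non-nucleophilic base spares the base-sensitive C2-unsubstituted pyrone and also engages the chelated 5-OH.

**Step 5**
Reactants: 8 5,7-bis(methoxymethoxy)chromen-4-one; 6 8-(4-bromophenoxy)-7-methoxy-5-(methoxymethoxy)-2-(4-methoxyphenyl)chromen-4-one
Product: 10 8-{4-[5,7-bis(methoxymethoxy)-4-oxochromen-2-yl]phenoxy}-7-methoxy-5-(methoxymethoxy)-2-(4-methoxyphenyl)chromen-4-one, via 2-chlorozincio chromone 9 (not isolated)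
Conditions: 8 (1.3 equiv), TMPZnCl·LiCl (1.2 equiv, Mg-free), THF, 25 °C; then 6 (1.0 equiv), Pd(OAc)2 (4 mol %), SPhos (8 mol %), 50 °C
Reagents that add atoms: none
Why: TMPZnCl·LiCl removes the C2–H of the γ-pyrone ring of 8, the most acidic C–H of the molecule because it sits on an sp2 carbon bound to ring O1 and vinylogous to C4=O, and so turns the natural acceptor carbon of the chromone into the covalent, non-fragmenting carbon nucleophile 9 (polarity reversal). Pd(0)/SPhos then inserts into the only C–Br bond of 6, and zinc-to-palladium transmetalation followed by reductive elimination forms the aryl C1–pyrone C2 bond, which completes the second flavone nucleus in the same operation that joins the halves. The closest known reaction type is the regioselective C2 zincation of 5,7-dialkoxychromones followed by Negishi cross-coupling with aryl halides to give flavones. No ring is closed and no stereocentre is created. The step needs C2 over C3 selectivity, which the magnesium- and boron-free amide secures (a Lewis acid on C4=O would steer the base to C3), and selectivity against the arene C6–H and C8–H next to the acetal oxygens, which the low basicity of the zinc amide secures. Keeping 8 in slight excess over the base leaves no amide to metalate C3–H of 6, and the organozinc should leave both pyrone carbonyls, the MOM acetals and the methyl ethers untouched.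

**Step 6**
Reactants: 10 8-{4-[5,7-bis(methoxymethoxy)-4-oxochromen-2-yl]phenoxy}-7-methoxy-5-(methoxymethoxy)-2-(4-methoxyphenyl)chromen-4-one
Product: 11 8-[4-(5,7-dihydroxy-4-oxochromen-2-yl)phenoxy]-5-hydroxy-7-methoxy-2-(4-methoxyphenyl)chromen-4-one (target)
Conditions: conc. HCl (cat.), MeOH–THF, 50 °C
Reagents that add atoms: none
Why: Acid-catalysed acetal exchange (MOM cleavage) should free the three phenols at once while the aryl methyl ethers and the diaryl ether stay inert, and the acid is far milder than a Wessely–Moser rearrangement of the 5-hydroxy-8-aryloxy ring would need.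

**Compound list**
1 | 5-hydroxy-7-methoxy-2-(4-methoxyphenyl)chromen-4-one (7,4'-di-O-methylapigenin) | COc1ccc(-c2cc(=O)c3c(O)cc(OC)cc3o2)cc1 | starting material
2 | potassium 5-hydroxy-7-methoxy-2-(4-methoxyphenyl)-4-oxochromen-8-yl sulfate | COc1ccc(-c2cc(=O)c3c(O)cc(OC)c(OS(=O)(=O)[O-])c3o2)cc1.[K+] | intermediate
3 | 5,8-dihydroxy-7-methoxy-2-(4-methoxyphenyl)chromen-4-one | COc1ccc(-c2cc(=O)c3c(O)cc(OC)c(O)c3o2)cc1 | intermediate
4 | bis(4-bromophenyl)iodonium triflate | Brc1ccc([I+]c2ccc(Br)cc2)cc1.[O-]S(=O)(=O)C(F)(F)F | starting material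
5 | 8-(4-bromophenoxy)-5-hydroxy-7-methoxy-2-(4-methoxyphenyl)chromen-4-one | COc1ccc(-c2cc(=O)c3c(O)cc(OC)c(Oc4ccc(Br)cc4)c3o2)cc1 | intermediate
6 | 8-(4-bromophenoxy)-7-methoxy-5-(methoxymethoxy)-2-(4-methoxyphenyl)chromen-4-one | COc1ccc(-c2cc(=O)c3c(OCOC)cc(OC)c(Oc4ccc(Br)cc4)c3o2)cc1 | intermediate
7 | 5,7-dihydroxychromen-4-one | O=c1ccoc2cc(O)cc(O)c12 | starting material
8 | 5,7-bis(methoxymethoxy)chromen-4-one | COCOc1cc(OCOC)c2c(=O)ccoc2c1 | intermediate
9 | [5,7-bis(methoxymethoxy)-4-oxochromen-2-yl]zinc chloride | COCOc1cc(OCOC)c2c(=O)cc([Zn]Cl)oc2c1 | intermediate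
10 | 8-{4-[5,7-bis(methoxymethoxy)-4-oxochromen-2-yl]phenoxy}-7-methoxy-5-(methoxymethoxy)-2-(4-methoxyphenyl)chromen-4-one | COc1ccc(-c2cc(=O)c3c(OCOC)cc(OC)c(Oc4ccc(-c5cc(=O)c6c(OCOC)cc(OCOC)cc6o5)cc4)c3o2)cc1 | intermediate
11 | 8-[4-(5,7-dihydroxy-4-oxochromen-2-yl)phenoxy]-5-hydroxy-7-methoxy-2-(4-methoxyphenyl)chromen-4-one | COc1ccc(-c2cc(=O)c3c(O)cc(OC)c(Oc4ccc(-c5cc(=O)c6c(O)cc(O)cc6o5)cc4)c3o2)cc1 | target

Total step count: 6. Longest linear sequence: 5 (steps 1, 2, 3, 5, 6).

**Steps most likely to fail**

Step 5. The zincation may lose site selectivity, drifting to C3 or to the arene positions next to the acetal oxygens. Protodezincation may also outrun a slow transmetalation with the hindered, poorly soluble bromide.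
The fallback replaces polarity reversal by a polarity-matched addition. It sets out from 6 and 8 and returns at 10.
- Miyaura borylation of 6 (B2pin2, Pd(dppf)Cl2, KOAc, dioxane, 90 °C) should give the pinacol boronate F1.
- Rh(I)-catalysed conjugate addition of this boronate to the unmetalated chromone 8 ([Rh(cod)OH]2, dioxane–H2O, 60 °C) should give the racemic flavanone F2.
- Dehydrogenation with DDQ (dioxane, reflux) erases the transient stereocentre and gives 10.

Step 2. Single-electron oxidation of the quinol monoanion, by the I(III) salt or by traces of air, may lead towards the 5,8-quinone and compete with ligand coupling.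
The fallback uses addition–elimination on an activated arene. It sets out from 3 and returns at 5.
- SNAr of the 8-phenolate on 1-fluoro-4-nitrobenzene (K2CO3, DMF, 60 °C, Ar) should give the 4-nitrophenyl ether F3.
- Hydrogenation (H2, Pd/C, THF) should give the aniline F4.
- Sandmeyer bromination (t-BuONO, CuBr2, MeCN) gives 5.

Step 1. Conversion may be low and over-oxidation is typical of persulfate hydroxylation. Slow opening of the pyrone in aqueous alkali is a further risk.
The fallback inverts the roles in the ether formation, so that the flavone becomes the electrophile. It sets out from 1 and returns at 6, bypassing steps 1–3.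
- MOM protection of 1 (NaH, MOMCl, DMF) should give the 5-O-MOM flavone F5.
- Electrophilic iodination (NIS, DMF, rt), which should go to C8 once the 5-oxygen is alkylated, should give the 8-iodoflavone F6.
- Ullmann ether coupling with 4-bromophenol (CuI, picolinic acid, K3PO4, DMSO, 90 °C), selective for the C–I bond, gives 6.

**Further compounds**
F1 | step 5 | 7-methoxy-5-(methoxymethoxy)-2-(4-methoxyphenyl)-8-[4-(4,4,5,5-tetramethyl-1,3,2-dioxaborolan-2-yl)phenoxy]chromen-4-one | COc1ccc(-c2cc(=O)c3c(OCOC)cc(OC)c(Oc4ccc(B5OC(C)(C)C(C)(C)O5)cc4)c3o2)cc1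
F2 | step 5 | racemic 8-{4-[5,7-bis(methoxymethoxy)-4-oxochroman-2-yl]phenoxy}-7-methoxy-5-(methoxymethoxy)-2-(4-methoxyphenyl)chromen-4-one | COc1ccc(-c2cc(=O)c3c(OCOC)cc(OC)c(Oc4ccc(C5CC(=O)c6c(OCOC)cc(OCOC)cc6O5)cc4)c3o2)cc1
F3 | step 2 | 5-hydroxy-7-methoxy-2-(4-methoxyphenyl)-8-(4-nitrophenoxy)chromen-4-one | COc1ccc(-c2cc(=O)c3c(O)cc(OC)c(Oc4ccc([N+](=O)[O-])cc4)c3o2)cc1
F4 | step 2 | 8-(4-aminophenoxy)-5-hydroxy-7-methoxy-2-(4-methoxyphenyl)chromen-4-one | COc1ccc(-c2cc(=O)c3c(O)cc(OC)c(Oc4ccc(N)cc4)c3o2)cc1
F5 | step 1 | 7-methoxy-5-(methoxymethoxy)-2-(4-methoxyphenyl)chromen-4-one | COc1ccc(-c2cc(=O)c3c(OCOC)cc(OC)cc3o2)cc1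
F6 | step 1 | 8-iodo-7-methoxy-5-(methoxymethoxy)-2-(4-methoxyphenyl)chromen-4-one | COc1ccc(-c2cc(=O)c3c(OCOC)cc(OC)c(I)c3o2)cc1
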